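The ladder (rings B, C and D) holds only two methylene carbons, C4 and C5, both in the terminal ring D (C3–C6). The route therefore rests on cutting C3–C4 and C5–C6: ring D is added last, as the two carbons of dichloroketene, to the strained C3=C6 bond of a tricyclic cyclobutene, and the carbonyl oxygen and both chlorines are then erased. One thermal [2+2] cycloaddition closes ring D and sets C3 and C6, cis-fused and anti to ring B. Its precursor is the enantiopure ring A–ring B–bicyclo[2.2.0]hex-2-ene tricycle carrying the C11 octyl chain, which ends in a primary chloride that is an inert spectator and later the site of etherification.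

Key step: step 11

Assumption: with cyclobutenone the (R)-oxazaborolidinium catalyst of step 4 is taken to expose the enone face that leads to the (1R,6R) adduct 8; this sense is not secure, and if the first run shows the opposite, the equally available (S)-catalyst is used and nothing else changes.

Atom labels: bicyclic intermediates use bicyclo[4.2.0]octane numbering. All polycyclic intermediates use the numbering of the final core, tetracyclo[6.4.0.0^2,7.0^3,6]dodecane: ring A = C1, C8–C12 (chain on C11); ring B = C1, C2, C7, C8; ring C = C2, C3, C6, C7; ring D = C3–C6.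

Step 1
Reactants: 1 chloroprene (2-chlorobuta-1,3-diene); 2 1-bromo-8-chlorooctane
Product: 4 2-(8-chlorooctyl)buta-1,3-diene, via buta-1,3-dien-2-ylmagnesium chloride 3 (not isolated)
Conditions: Mg, ZnCl2 (cat.), BrCH2CH2Br (cat.), THF, reflux; then 2, Li2CuCl4 (3 mol %), THF, −10 → 0 °C
Reagents that add atoms: none
Why: Copper-catalysed Grignard–alkyl halide cross-coupling, in which the dienyl Grignard reagent reacts through C2 and substitutes the primary C–Br bond far faster than the C–Cl bond; no stereocentre is formed.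

Step 2
Reactants: 5 3-oxocyclobutane-1-carboxylic acid
Product: 6 3-bromocyclobutan-1-one
Conditions: HgO (red), Br2, MgSO4, CH2Cl2, reflux, dark
Reagents that add atoms: bromine, BrBr
Why: Cristol–Firth variant of the Hunsdiecker bromodecarboxylation, the acyl hypobromite losing CO2 to a secondary radical that is capped by bromine while the ketone stays untouched.

Step 3
Reactants: 6 3-bromocyclobutan-1-one
Product: 7 cyclobut-2-en-1-one
Conditions: n-Bu3N, CH2Cl2, rt; vacuum transfer, kept as a cold CH2Cl2 solution and used at once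
Reagents that add atoms: none
Why: E1cB dehydrobromination of a β-bromoketone by a hindered amine gives the strained enone, which is handled cold to avoid oligomerisation.

Step 4
Reactants: 7 cyclobut-2-en-1-one; 4 2-(8-chlorooctyl)buta-1,3-diene
Product: 8 (1R,6R)-3-(8-chlorooctyl)bicyclo[4.2.0]oct-3-en-7-one (cis-fused)
Conditions: (R)-3,3-diphenyl-1-(o-tolyl)tetrahydro-1H,3H-pyrrolo[1,2-c][1,3,2]oxazaborole (20 mol %), Tf2NH (18 mol %), CH2Cl2, −78 → −40 °C
Reagents that add atoms: none
Why: Enantioselective Diels–Alder reaction under chiral oxazaborolidinium Lewis acid catalysis: the carbonyl-bound enone is attacked suprafacially on its unshielded face, which makes C1–H and C6–H cis and fixes their absolute sense, while the activated dienophile steers the 2-alkyl diene to the "para" orientation (chain on C3, 1,4 to C6).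

Step 5
Reactants: 8 (1R,6R)-3-(8-chlorooctyl)bicyclo[4.2.0]oct-3-en-7-one
Product: 9 (1R,3S,6R)-3-(8-chlorooctyl)bicyclo[4.2.0]octan-7-one (chain cis to the four-membered ring)
Conditions: H2 (1 atm), 5% Pd/C, EtOAc, rt
Reagents that add atoms: none
Why: Heterogeneous catalytic hydrogenation delivers H2 to the convex face of the cis-fused bicycle (the face of H1 and H6), which sets C3 with the chain on the side of the four-membered ring; the cyclobutanone and the alkyl chloride are inert.

Step 6
Reactants: 9 (1R,3S,6R)-3-(8-chlorooctyl)bicyclo[4.2.0]octan-7-one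
Product: 11 (1R,3S,6R)-3-(8-chlorooctyl)bicyclo[4.2.0]oct-7-en-7-yl trifluoromethanesulfonate, via lithium enolate 10 (not isolated)
Conditions: LiHMDS, THF, −78 °C; PhNTf2, −78 → 0 °C
Reagents that add atoms: N-phenylbis(trifluoromethanesulfonimide), O=S(=O)(N(c1ccccc1)S(=O)(=O)C(F)(F)F)C(F)(F)F
Why: Kinetic enolisation occurs at the C8 methylene (enolisation towards the ring-fusion carbon C6 would place the double bond at the ring fusion and is more strained) and O-triflation traps the enolate; no stereocentre is touched.

Step 7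
Reactants: 11 (1R,3S,6R)-3-(8-chlorooctyl)bicyclo[4.2.0]oct-7-en-7-yl trifluoromethanesulfonate
Product: 12 (1R,3S,6S)-3-(8-chlorooctyl)bicyclo[4.2.0]oct-7-ene
Conditions: Pd(OAc)2 (5 mol %), PPh3 (10 mol %), HCO2H, n-Bu3N, DMF, 50 °C
Reagents that add atoms: none
Why: Palladium-catalysed formate reduction of an enol triflate: zerovalent palladium inserts into the C–OTf bond, formate supplies hydride with loss of CO2 and reductive elimination gives the cyclobutene; the primary alkyl chloride does not undergo oxidative addition.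

Step 8
Reactants: 12 (1R,3S,6S)-3-(8-chlorooctyl)bicyclo[4.2.0]oct-7-ene; 13 maleic anhydride
Product: 14 ring A–ring B–ring C anhydride (C3 and C6 bridged by C(=O)–O–C(=O); ring C cis-fused to ring B and anti to ring A)
Conditions: hν (λ > 300 nm, Pyrex), acetophenone (sensitiser), EtOAc, 5–10 °C
Reagents that add atoms: none
Why: Triplet-sensitised [2+2] photocycloaddition: excited maleic anhydride adds stepwise to the exo face of the cyclobutene, away from ring A, so C2 and C7 become cis to each other and anti to ring A; the anhydride-bearing centres C3 and C6 are erased in step 10, so either orientation of the anhydride serves.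

Step 9
Reactants: 14 ring A–ring B–ring C anhydride
Product: 15 the corresponding cis-C3,C6-dicarboxylic acid
Conditions: H2O, THF, 50 °C
Reagents that add atoms: water, O
Why: Acyl substitution by water opens the strained cis-fused cyclic anhydride to the cis-diacid without touching any stereocentre.

Step 10
Reactants: 15 cis-C3,C6-dicarboxylic acid
Product: 16 ring A–ring B–cyclobutene tricycle (C3=C6 in a bicyclo[2.2.0]hex-2-ene; ring fusions cis; ring A anti to the cyclobutene; chain on C11 cis to ring B)
Conditions: Pb(OAc)4, pyridine, 45–50 °C, N2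
Reagents that add atoms: none
Why: Oxidative bisdecarboxylation of a vicinal cis-diacid with Pb(OAc)4 expels two CO2 and leaves the C3=C6 double bond at a temperature well below the electrocyclic opening of the bicyclo[2.2.0]hexene; the C3 and C6 stereocentres are destroyed and the chloride is inert.

Step 11
Reactants: 16 ring A–ring B–cyclobutene tricycle; 17 trichloroacetyl chloride
Product: 19 11-(8-chlorooctyl)-5,5-dichlorotetracyclo[6.4.0.0^2,7.0^3,6]dodecan-4-one (all ring fusions cis; adjacent rings anti), via dichloroketene 18 (not isolated)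
Conditions: Zn dust (activated), Cl3CCOCl (slow addition), Et2O–DME, ultrasound, 15–20 °C
Reagents that add atoms: none
Why: Zinc strips two chlorines from 17 to give dichloroketene, whose electrophilic central carbon attacks the strained, pyramidalised C3=C6 π bond in a concerted but asynchronous thermal [2+2] cycloaddition that makes C3–C4 slightly ahead of C5–C6. The closest known reaction type is the dichloroketene cycloaddition to unactivated and strained cycloalkenes followed by reductive dechlorination. Ring D (C3–C6) is closed in a single intermolecular two-bond annulation of a C2 unit onto the alkene, suprafacial on the alkene, so no exo or endo cyclisation mode applies. C3 and C6 are set together: suprafacial addition makes the ring C–ring D fusion cis, and approach to the exo face of the bicyclo[2.2.0]hex-2-ene, away from ring B (C1 and C8), makes it anti. The step needs only this facial selectivity, which ring B secures by blocking the concave face; the orientation of the ketene is irrelevant because C4 and C5 both end as CH2, and the cyclobutene is the only alkene while the alkyl chloride is inert to Zn and ZnCl2. Working in the dark near ambient temperature with DME to tie up ZnCl2 keeps the cyclobutene from opening to a cyclohexadiene or isomerising.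

Step 12
Reactants: 19 11-(8-chlorooctyl)-5,5-dichlorotetracyclo[6.4.0.0^2,7.0^3,6]dodecan-4-one
Product: 21 11-(8-chlorooctyl)tetracyclo[6.4.0.0^2,7.0^3,6]dodecan-4-one, via 5-monochloroketone 20 (not isolated)
Conditions: Zn dust, AcOH, rt
Reagents that add atoms: none
Why: Reductive dehalogenation of an α,α-dichloroketone by zinc proceeds twice through a zinc enolate that AcOH protonates; the unactivated primary chloride and the ring-fusion centres are untouched.

Step 13
Reactants: 21 11-(8-chlorooctyl)tetracyclo[6.4.0.0^2,7.0^3,6]dodecan-4-one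
Product: 22 the C4 tosylhydrazone of 21 (E/Z mixture)
Conditions: TsNHNH2, EtOH, rt → 40 °C
Reagents that add atoms: p-toluenesulfonohydrazide, Cc1ccc(cc1)S(=O)(=O)NN
Why: Hydrazone condensation is fast with the strained, unhindered cyclobutanone and needs no strong acid or base.

Step 14
Reactants: 22 C4 tosylhydrazone
Product: 25 (1S,2R,3R,6S,7S,8R,11S)-11-(8-chlorooctyl)tetracyclo[6.4.0.0^2,7.0^3,6]dodecane, via N-boryl tosylhydrazine 23 (not isolated), via C4 diazene 24 (not isolated)
Conditions: catecholborane, CHCl3, 0 °C → rt; then NaOAc·3H2O, 55 °C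
Reagents that add atoms: none
Why: Tosylhydrazone reduction with catecholborane (mild variant of the Caglioti reduction): hydride adds to C4, acetate triggers loss of sulfinate, and the diazene loses N2 near 55 °C, far below the thermal limit of the ladder and without a base strong enough to attack the alkyl chloride.

Step 15
Reactants: 25 (1S,2R,3R,6S,7S,8R,11S)-11-(8-chlorooctyl)tetracyclo[6.4.0.0^2,7.0^3,6]dodecane; 26 2,2-dimethyl-1,3-dioxan-5-ol
Product: 29 2,2-dimethyl-5-{[8-(ladderan-11-yl)octyl]oxy}-1,3-dioxane (core configuration as in 25), via sodium 2,2-dimethyl-1,3-dioxan-5-olate 27 (not isolated), via alkyl iodide 28 (not isolated)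
Conditions: 26 (3 equiv), NaH, DMF, 0 °C → rt; then 25, NaI (0.2 equiv), 60 °C
Reagents that add atoms: none
Why: Williamson ether synthesis with Finkelstein (iodide) catalysis: SN2 at the unhindered primary carbon by the secondary alkoxide, the 1,3-acetonide forcing alkylation at the central glycerol oxygen.

Step 16
Reactants: 29 acetonide ether
Product: 30 2-({8-[(1S,2R,3R,6S,7S,8R,11S)-tetracyclo[6.4.0.0^2,7.0^3,6]dodecan-11-yl]octyl}oxy)propane-1,3-diol (CNP0193334.1)
Conditions: AcOH/H2O (4:1), THF, 40 °C
Reagents that add atoms: water, O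
Why: Acid-catalysed acetal hydrolysis frees the 1,3-diol; the saturated ladder carries no acid-labile function.

Compound list

1 | chloroprene (2-chlorobuta-1,3-diene) | C=CC(Cl)=C | starting material
2 | 1-bromo-8-chlorooctane | ClCCCCCCCCBr | starting material
3 | buta-1,3-dien-2-ylmagnesium chloride | C=CC(=C)[Mg]Cl | intermediate (not isolated)
4 | 2-(8-chlorooctyl)buta-1,3-diene | ClCCCCCCCCC(=C)C=C | intermediate
5 | 3-oxocyclobutane-1-carboxylic acid | O=C1CC(C1)C(=O)O | starting material
6 | 3-bromocyclobutan-1-one | O=C1CC(Br)C1 | intermediate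
7 | cyclobut-2-en-1-one | O=C1C=CC1 | intermediate
8 | (1R,6R)-3-(8-chlorooctyl)bicyclo[4.2.0]oct-3-en-7-one | ClCCCCCCCCC1=CC[C@@H]2[C@H](C1)CC2=O | intermediate
9 | (1R,3S,6R)-3-(8-chlorooctyl)bicyclo[4.2.0]octan-7-one | ClCCCCCCCC[C@H]1CC[C@@H]2[C@H](C1)CC2=O | intermediate
10 | lithium enolate of 9 (C7–OLi, C7=C8) | ClCCCCCCCC[C@H]1CC[C@@H]2[C@H](C1)C=C2O[Li] | intermediate (not isolated)
11 | (1R,3S,6R)-3-(8-chlorooctyl)bicyclo[4.2.0]oct-7-en-7-yl trifluoromethanesulfonate | ClCCCCCCCC[C@H]1CC[C@@H]2[C@H](C1)C=C2OS(=O)(=O)C(F)(F)F | intermediate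
12 | (1R,3S,6S)-3-(8-chlorooctyl)bicyclo[4.2.0]oct-7-ene | ClCCCCCCCC[C@H]1CC[C@@H]2[C@H](C1)C=C2 | intermediate
13 | maleic anhydride | O=C1OC(=O)C=C1 | starting material
14 | ring A–ring B–ring C anhydride (8-(8-chlorooctyl)tricyclo[4.4.0.0^2,5]decane-3,4-dicarboxylic anhydride skeleton; cis,anti,cis; anhydride anti to ring B) | ClCCCCCCCC[C@H]1CC[C@@H]2[C@H](C1)[C@H]1[C@@H]3C(=O)OC(=O)[C@@H]3[C@@H]21 | intermediate
15 | cis-dicarboxylic acid from 14 | ClCCCCCCCC[C@H]1CC[C@@H]2[C@H](C1)[C@H]1[C@H](C(=O)O)[C@H](C(=O)O)[C@@H]21 | intermediate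
16 | ring A–ring B–cyclobutene tricycle (8-(8-chlorooctyl)tricyclo[4.4.0.0^2,5]dec-3-ene skeleton; C3=C6 in core numbering; cis,anti) | ClCCCCCCCC[C@H]1CC[C@@H]2[C@H](C1)[C@H]1C=C[C@@H]21 | intermediate (key-step precursor)
17 | trichloroacetyl chloride | ClC(Cl)(Cl)C(Cl)=O | starting material
18 | dichloroketene | ClC(Cl)=C=O | intermediate (not isolated)
19 | 11-(8-chlorooctyl)-5,5-dichlorotetracyclo[6.4.0.0^2,7.0^3,6]dodecan-4-one | ClCCCCCCCC[C@H]1CC[C@@H]2[C@H](C1)[C@H]1[C@@H]3C(=O)C(Cl)(Cl)[C@@H]3[C@@H]21 | intermediate (key-step product)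
20 | 5-chloro-11-(8-chlorooctyl)tetracyclo[6.4.0.0^2,7.0^3,6]dodecan-4-one (C5 epimers) | ClCCCCCCCC[C@H]1CC[C@@H]2[C@H](C1)[C@H]1[C@@H]3C(=O)C(Cl)[C@@H]3[C@@H]21 | intermediate (not isolated)
21 | 11-(8-chlorooctyl)tetracyclo[6.4.0.0^2,7.0^3,6]dodecan-4-one | ClCCCCCCCC[C@H]1CC[C@@H]2[C@H](C1)[C@H]1[C@@H]3C(=O)C[C@@H]3[C@@H]21 | intermediate
22 | C4 tosylhydrazone of 21 (E/Z) | ClCCCCCCCC[C@H]1CC[C@@H]2[C@H](C1)[C@H]1[C@@H]3C(=NNS(=O)(=O)c4ccc(C)cc4)C[C@@H]3[C@@H]21 | intermediate
23 | N-(1,3,2-benzodioxaborol-2-yl) tosylhydrazine at C4 (C4 epimers) | ClCCCCCCCC[C@H]1CC[C@@H]2[C@H](C1)[C@H]1[C@@H]3C(N(NS(=O)(=O)c4ccc(C)cc4)B4Oc5ccccc5O4)C[C@@H]3[C@@H]21 | intermediate (not isolated)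
24 | C4 diazene (C4 epimers) | ClCCCCCCCC[C@H]1CC[C@@H]2[C@H](C1)[C@H]1[C@@H]3C(N=N)C[C@@H]3[C@@H]21 | intermediate (not isolated)
25 | (1S,2R,3R,6S,7S,8R,11S)-11-(8-chlorooctyl)tetracyclo[6.4.0.0^2,7.0^3,6]dodecane | ClCCCCCCCC[C@H]1CC[C@@H]2[C@H](C1)[C@H]1[C@@H]3CC[C@@H]3[C@@H]21 | intermediate
26 | 2,2-dimethyl-1,3-dioxan-5-ol | CC1(C)OCC(O)CO1 | starting material
27 | sodium 2,2-dimethyl-1,3-dioxan-5-olate | CC1(C)OCC(O[Na])CO1 | intermediate (not isolated)
28 | (1S,2R,3R,6S,7S,8R,11S)-11-(8-iodooctyl)tetracyclo[6.4.0.0^2,7.0^3,6]dodecane | ICCCCCCCC[C@H]1CC[C@@H]2[C@H](C1)[C@H]1[C@@H]3CC[C@@H]3[C@@H]21 | intermediate (not isolated)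
29 | 2,2-dimethyl-5-{[8-(ladderan-11-yl)octyl]oxy}-1,3-dioxane | CC1(C)OCC(CO1)OCCCCCCCC[C@H]1CC[C@@H]2[C@H](C1)[C@H]1[C@@H]3CC[C@@H]3[C@@H]21 | intermediate
30 | 2-({8-[(1S,2R,3R,6S,7S,8R,11S)-tetracyclo[6.4.0.0^2,7.0^3,6]dodecan-11-yl]octyl}oxy)propane-1,3-diol | OCC(CO)OCCCCCCCC[C@H]1CC[C@@H]2[C@H](C1)[C@H]1[C@@H]3CC[C@@H]3[C@@H]21 | target

Total step count: 16. Longest linear sequence: 15 steps (steps 2–16); step 1 is a one-step branch that joins at step 4.

Steps most likely to fail

1. Step 11 (key step). What may go wrong: ZnCl2-promoted isomerisation or oligomerisation of the strained cyclobutene, or self-condensation of the ketene, outruns the cycloaddition; exo facial control may also be incomplete. Fallback, which replaces the thermal ketene addition by a photochemical two-carbon annulation, sets out from 16 and returns to the route at 25. Acetophenone-sensitised irradiation of 16 with maleic anhydride 13 should add, again on the exo face, to give the ring D anhydride F1. Water in THF opens it to the ring D diacid F2. Pb(OAc)4 in pyridine at 45 °C removes both carboxyl groups to give the ladder alkene F3 (C4=C5). Diimide, generated from KO2C–N=N–CO2K and AcOH in MeOH at 0 °C, saturates F3 to 25.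

2. Step 4. What may go wrong: the very reactive cyclobutenone reacts partly without the catalyst, or the catalyst differentiates the enone faces poorly, so enantiocontrol (and possibly "para" regiocontrol) is eroded. Fallback, which replaces asymmetric catalysis by resolution, sets out from 4 and 7 and returns at 8. The uncatalysed cycloaddition in CH2Cl2 at rt should give the racemic enone F4. NaBH4 in MeOH at −20 °C reduces it from the convex face to the racemic endo alcohol F5. Esterification with (S)-O-acetylmandelic acid (DCC, DMAP) gives two diastereomeric esters that are separated by chromatography or crystallisation, the (1R,6R)-series mandelate F6 being kept; its configuration is assigned by the usual NMR anisotropy analysis of mandelates. LiOH in THF/H2O releases the enantiopure alcohol F7, and Dess–Martin periodinane oxidises it back to 8.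

3. Step 10. What may go wrong: over-oxidation by the lead reagent (acetoxylation, lactone formation) and incomplete decarboxylation, with loss of the sensitive cyclobutene. Fallback, which brings in the two carbons as vinylene carbonate and releases the alkene by deoxygenation of a diol, sets out from 12 and returns at 16. Acetone-sensitised photocycloaddition of vinylene carbonate to the exo face of 12 should give the cyclic carbonate F8. KOH in MeOH/H2O gives the cis-diol F9. 1,1'-Thiocarbonyldiimidazole in toluene at 60 °C gives the cyclic thionocarbonate F10. Corey–Winter olefination in its mild form (1,3-dimethyl-2-phenyl-1,3,2-diazaphospholidine, 40 °C) extrudes CO2 and sulfur to give 16 below its ring-opening temperature.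

Further compounds

F1 | step 11 | ring D anhydride (C4 and C5 bridged by C(=O)–O–C(=O), anti to ring C) | ClCCCCCCCC[C@H]1CC[C@@H]2[C@H](C1)[C@H]1[C@@H]3[C@H]4C(=O)OC(=O)[C@H]4[C@@H]3[C@@H]21
F2 | step 11 | ring D cis-C4,C5-dicarboxylic acid | ClCCCCCCCC[C@H]1CC[C@@H]2[C@H](C1)[C@H]1[C@@H]3[C@@H](C(=O)O)[C@@H](C(=O)O)[C@@H]3[C@@H]21
F3 | step 11 | 11-(8-chlorooctyl)tetracyclo[6.4.0.0^2,7.0^3,6]dodec-4-ene | ClCCCCCCCC[C@H]1CC[C@@H]2[C@H](C1)[C@H]1[C@@H]3C=C[C@@H]3[C@@H]21
F4 | step 4 | racemic cis-3-(8-chlorooctyl)bicyclo[4.2.0]oct-3-en-7-one (both enantiomers) | ClCCCCCCCCC1=CC[C@@H]2[C@H](C1)CC2=O.ClCCCCCCCCC1=CC[C@H]2[C@@H](C1)CC2=O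
F5 | step 4 | racemic endo-3-(8-chlorooctyl)bicyclo[4.2.0]oct-3-en-7-ol (OH on the concave face; both enantiomers) | ClCCCCCCCCC1=CC[C@@H]2[C@H](C1)C[C@@H]2O.ClCCCCCCCCC1=CC[C@H]2[C@@H](C1)C[C@H]2O
F6 | step 4 | (S)-O-acetylmandelate of the (1R,6R)-series endo alcohol | ClCCCCCCCCC1=CC[C@@H]2[C@H](C1)C[C@@H]2OC(=O)[C@@H](OC(C)=O)c1ccccc1
F7 | step 4 | (1R,6R)-series endo-3-(8-chlorooctyl)bicyclo[4.2.0]oct-3-en-7-ol, single enantiomer | ClCCCCCCCCC1=CC[C@@H]2[C@H](C1)C[C@@H]2O
F8 | step 10 | ring A–ring B–ring C cyclic carbonate (C3 and C6 bridged by O–C(=O)–O, anti to ring B) | ClCCCCCCCC[C@H]1CC[C@@H]2[C@H](C1)[C@H]1[C@@H]3OC(=O)O[C@@H]3[C@@H]21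
F9 | step 10 | ring A–ring B–ring C cis-C3,C6-diol | ClCCCCCCCC[C@H]1CC[C@@H]2[C@H](C1)[C@H]1[C@H](O)[C@H](O)[C@@H]21
F10 | step 10 | cyclic thionocarbonate of F9 | ClCCCCCCCC[C@H]1CC[C@@H]2[C@H](C1)[C@H]1[C@@H]3OC(=S)O[C@@H]3[C@@H]21
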